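Cuts: the three MOM ethers go first. Ring C is opened at O1–C2 and at C3–OH (oxidative closure of a 2'-hydroxychalcone), and the chalcone is split at C2–C3 into a ring A acetophenone and a ring B aldehyde.
The acetyl group is taken off ring A at C4–C4a (formylation, methyl addition, oxidation), which leaves 2-(1,1-dimethylallyl)phloroglucinol.
Enabling feature: ring A has oxygen on C5, C7 and C8a, and C8, which holds the quaternary carbon of the 1,1-dimethylallyl group, sits between C7–O and C8a–O. This is the pattern of a 3,5-dioxo ester closed through its C6 methylene, so ring A is cut at C8–C7 (C7 and C8a are still equivalent) and the chain at its C4–C5 bond into two commercial esters.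
Ring B: the pyran ring is traced to a 1,1-dimethylpropargyl ether on O4' of 2-bromo-4,5-dihydroxybenzaldehyde (new bond at C3'), and the C2' prenyl group takes the place of the bromine.
Forward order: chain, ring A, acetophenone; in parallel the pyran ring and then the prenyl group on ring B; aldol union; ring C last; deprotection.
Stereochemistry: the target has no stereocentre. The E enone is the thermodynamic aldol product, and the racemic centres of two intermediates are erased by the oxidation that follows them.

Key step: step 2

Remark: 4 is drawn in its triketo form although it should be largely enolised, and 12 is taken as a catalogue compound.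

Step 1
Reactants: 1 methyl 3,3-dimethylpent-4-enoate; 2 methyl acetoacetate
Product: 4 methyl 7,7-dimethyl-3,5-dioxonon-8-enoate, via acetoacetate dianion 3 (not isolated)
Conditions: 2 (2.2 equiv), NaH, THF, 0 °C; n-BuLi, 0 °C; 1, 0 °C to rt; 1 M HCl, 0 °C
Reagents that add atoms: none
Why: Acylation of a β-keto ester dianion (crossed Claisen condensation) is known to take place at the terminal carbanion with simple alkyl esters, the surplus dianion takes up the acidic proton of 4, and the vinyl group and the quaternary carbon of 1 are spectators.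

Step 2
Reactants: 4 methyl 7,7-dimethyl-3,5-dioxonon-8-enoate
Product: 6 2-(2-methylbut-3-en-2-yl)benzene-1,3,5-triol, via trilithium trianion 5 (not isolated)
Conditions: LiN(i-Pr)2 (3.3 equiv), THF, −78 to 0 °C; DMPU, 60 °C, argon; AcOH, 0 °C
Reagents that add atoms: none
Why: Proposed new method: three equivalents of LiN(i-Pr)2 remove one proton each from C2, C4 and finally C6, and in trianion 5 the only non-stabilised carbanion, C6, closes on C1 either by addition–elimination at the ester or, after E1cB loss of methoxide from the C1–C2 enolate, by 6π closure of the dienylketene, after which loss of the last C6 proton gives the triphenolate of 6, so that ring A and the bond from the future C8 to its oxygenated neighbour arise in one event. The closest known reactions are the base-induced Claisen (Dieckmann-type) cyclisation of methyl 3,5-dioxohexanoate to phloroglucinol and of 5-oxoalkanoates to 2-alkylcyclohexane-1,3-diones, but a carbon that bears a tertiary alkyl group has not been used as the nucleophile. The ring closes in the allowed 6-(enolendo)-exo-trig mode, whereas C4 could reach C1 only through a four-membered ring. No stereocentre is formed. The selectivity needed is C-acylation through C6 over O-acylation through O5: in the fully deprotonated chain the lactone would be an enol ester that still carries an enolate and can reopen, while the carbocycle is withdrawn irreversibly as the aromatic triphenolate. DMPU is added because lithium bridging O3 and O5 holds the chain extended with C1 far from C6, whereas the solvent-separated polyanion should prefer the coiled form with its oxygens turned outwards, and the moderate temperature avoids a Cope shift of the dimethylallyl unit in partly protonated chains.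

Step 3
Reactants: 6 2-(2-methylbut-3-en-2-yl)benzene-1,3,5-triol
Product: 8 2,4,6-trihydroxy-3-(2-methylbut-3-en-2-yl)benzaldehyde, via aryl iminium chloride 7 (not isolated)
Conditions: POCl3, DMF, EtOAc, 0 °C to rt; H2O, rt
Reagents that add atoms: N,N-dimethylformamide CN(C)C=O; water O
Why: Vilsmeier–Haack formylation is the standard mild C-formylation of free phloroglucinols, the two open ring positions of 6 are equivalent, the first formyl group shuts off a second attack, and the DMF-buffered medium is too weakly acidic to protonate the vinyl group or the alkyl-bearing ring carbon.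

Step 4
Reactants: 8 2,4,6-trihydroxy-3-(2-methylbut-3-en-2-yl)benzaldehyde
Product: 9 2-hydroxy-4,6-bis(methoxymethoxy)-3-(2-methylbut-3-en-2-yl)benzaldehyde
Conditions: MOMCl (2.1 equiv), i-Pr2NEt, CH2Cl2, 0 °C to rt
Reagents that add atoms: chloromethyl methyl ether COCCl
Why: Chelation-controlled partial MOM protection, as known for 2,4,6-trihydroxyphenyl carbonyl compounds, should take the free 4-OH and the less crowded 6-OH and leave the 2-OH, which is hydrogen-bonded to the formyl oxygen and wedged between the formyl group and the quaternary carbon, so that the hydroxyl next to the future C8 is the one kept for O1.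

Step 5
Reactants: 9 2-hydroxy-4,6-bis(methoxymethoxy)-3-(2-methylbut-3-en-2-yl)benzaldehyde
Product: 10 1-[2-hydroxy-4,6-bis(methoxymethoxy)-3-(2-methylbut-3-en-2-yl)phenyl]ethanol (racemic)
Conditions: MeMgBr (2.5 equiv), THF, 0 °C; aq NH4Cl
Reagents that add atoms: methylmagnesium bromide C[Mg]Br
Why: Grignard addition to the aldehyde follows sacrificial deprotonation of the phenol, and the new carbinol centre is formed without control and needs none because step 6 removes it.

Step 6
Reactants: 10 1-[2-hydroxy-4,6-bis(methoxymethoxy)-3-(2-methylbut-3-en-2-yl)phenyl]ethanol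
Product: 11 1-[2-hydroxy-4,6-bis(methoxymethoxy)-3-(2-methylbut-3-en-2-yl)phenyl]ethanone
Conditions: activated MnO2, CH2Cl2, rt
Reagents that add atoms: none
Why: MnO2 oxidation of an electron-rich benzylic alcohol is neutral and selective, leaves the MOM ethers and the vinyl group alone, and should give the hydrogen-bonded 2-hydroxyacetophenone.

Step 7
Reactants: 12 2-bromo-4,5-dihydroxybenzaldehyde; 13 3-chloro-3-methylbut-1-yne
Product: 14 2-bromo-5-hydroxy-4-[(2-methylbut-3-yn-2-yl)oxy]benzaldehyde
Conditions: DBU (1.1 equiv), CuCl2·2H2O (1 mol %), MeCN, 0 °C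
Reagents that add atoms: none
Why: In this copper-catalysed propargylic etherification of a phenol, one equivalent of base ionises only the more acidic 4-OH para to the formyl group, in line with the known 4-O-selective alkylation of 3,4-dihydroxybenzaldehydes.

Step 8
Reactants: 14 2-bromo-5-hydroxy-4-[(2-methylbut-3-yn-2-yl)oxy]benzaldehyde
Product: 15 2-bromo-5-(methoxymethoxy)-4-[(2-methylbut-3-yn-2-yl)oxy]benzaldehyde
Conditions: MOMCl, i-Pr2NEt, CH2Cl2, 0 °C to rt
Reagents that add atoms: chloromethyl methyl ether COCCl
Why: Routine MOM protection of the one remaining phenol gives ring B the same protecting group as ring A, so that a single final step frees all hydroxyls.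

Step 9
Reactants: 15 2-bromo-5-(methoxymethoxy)-4-[(2-methylbut-3-yn-2-yl)oxy]benzaldehyde
Product: 16 5-bromo-8-(methoxymethoxy)-2,2-dimethyl-2H-chromene-6-carbaldehyde
Conditions: N,N-diethylaniline, 190 °C
Reagents that add atoms: none
Why: Aromatic propargyl Claisen rearrangement followed by 1,5-hydrogen shift and oxa-6π electrocyclisation is the standard route to 2,2-dimethylchromenes, and C3 is the only free ortho position because C5 carries the OMOM group, so the bromine ends up on C5 of the chromene next to the formyl group.

Step 10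
Reactants: 16 5-bromo-8-(methoxymethoxy)-2,2-dimethyl-2H-chromene-6-carbaldehyde; 17 1-bromo-3-methylbut-2-ene (prenyl bromide)
Product: 21 8-(methoxymethoxy)-2,2-dimethyl-5-(3-methylbut-2-en-1-yl)-2H-chromene-6-carbaldehyde, via lithium amino alkoxide 18 (not isolated), via aryllithium 19 (not isolated), via prenylated amino alkoxide 20 (not isolated)
Conditions: 1-methylpiperazine, n-BuLi, THF, −20 °C; 16; n-BuLi, −78 °C; 17, −78 to 0 °C; aq NH4Cl
Reagents that add atoms: none
Why: In situ masking of the aldehyde as a lithium α-amino alkoxide, bromine–lithium exchange and SN2 alkylation of the aryllithium at the primary carbon of the allylic bromide are established operations on bromobenzaldehydes, the exchange is far faster than MOM-directed deprotonation, and aqueous work-up releases the amine and the aldehyde.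

Step 11
Reactants: 11 1-[2-hydroxy-4,6-bis(methoxymethoxy)-3-(2-methylbut-3-en-2-yl)phenyl]ethanone; 21 8-(methoxymethoxy)-2,2-dimethyl-5-(3-methylbut-2-en-1-yl)-2H-chromene-6-carbaldehyde
Product: 22 (E)-1-[2-hydroxy-4,6-bis(methoxymethoxy)-3-(2-methylbut-3-en-2-yl)phenyl]-3-[8-(methoxymethoxy)-2,2-dimethyl-5-(3-methylbut-2-en-1-yl)-2H-chromen-6-yl]prop-2-en-1-one
Conditions: KOH, EtOH, rt
Reagents that add atoms: none
Why: Claisen–Schmidt condensation is routine with 2-hydroxy-4,6-bis(methoxymethoxy)acetophenones, E1cB dehydration gives the more stable E enone, and the MOM ethers and all isolated alkenes tolerate the base.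

Step 12
Reactants: 22 the E chalcone
Product: 24 3-hydroxy-5,7-bis(methoxymethoxy)-2-[8-(methoxymethoxy)-2,2-dimethyl-5-(3-methylbut-2-en-1-yl)-2H-chromen-6-yl]-8-(2-methylbut-3-en-2-yl)-4H-chromen-4-one, via trans dihydroflavonol 23 (not isolated)
Conditions: 30% aq H2O2, NaOH, MeOH, 0 °C to rt
Reagents that add atoms: hydrogen peroxide OO
Why: In the Algar–Flynn–Oyamada reaction, alkaline peroxide attacks only the electron-poor enone, the 2'-phenoxide closes ring C on Cβ to give racemic trans 23 and a second equivalent of peroxide dehydrogenates it, so both transient stereocentres disappear, while the prenyl, vinyl and chromene alkenes are inert to a nucleophilic oxidant.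

Step 13
Reactants: 24 the tris-MOM flavonol
Product: 25 Broussoflavonol D, 3,5,7-trihydroxy-2-[8-hydroxy-2,2-dimethyl-5-(3-methylbut-2-en-1-yl)-2H-chromen-6-yl]-8-(2-methylbut-3-en-2-yl)-4H-chromen-4-one
Conditions: HCl (1.25 M in MeOH), 40 °C
Reagents that add atoms: none
Why: Acid-catalysed acetal exchange with methanol cleaves aryl MOM ethers under conditions common for prenylated flavonoids, the prenyl group has no neighbouring hydroxyl to cyclise onto, the monosubstituted vinyl group needs far stronger acid for protonation, and the C4 carbonyl deactivates C8 towards ipso-protonation.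

Compound list
1 | methyl 3,3-dimethylpent-4-enoate | C=CC(C)(C)CC(=O)OC | starting material
2 | methyl acetoacetate | CC(=O)CC(=O)OC | starting material
3 | sodium lithium dianion of methyl acetoacetate | C=C([O-])C=C([O-])OC.[Na+].[Li+] | intermediate
4 | methyl 7,7-dimethyl-3,5-dioxonon-8-enoate | C=CC(C)(C)CC(=O)CC(=O)CC(=O)OC | intermediate
5 | trilithium trianion of 4 (deprotonated at C2, C4 and C6) | C=CC(C)(C)C=C([O-])C=C([O-])C=C([O-])OC.[Li+].[Li+].[Li+] | intermediate
6 | 2-(2-methylbut-3-en-2-yl)benzene-1,3,5-triol | C=CC(C)(C)c1c(O)cc(O)cc1O | intermediate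
7 | dimethyl[2,4,6-trihydroxy-3-(2-methylbut-3-en-2-yl)benzylidene]ammonium chloride | C=CC(C)(C)c1c(O)cc(O)c(C=[N+](C)C)c1O.[Cl-] | intermediate
8 | 2,4,6-trihydroxy-3-(2-methylbut-3-en-2-yl)benzaldehyde | C=CC(C)(C)c1c(O)cc(O)c(C=O)c1O | intermediate
9 | 2-hydroxy-4,6-bis(methoxymethoxy)-3-(2-methylbut-3-en-2-yl)benzaldehyde | C=CC(C)(C)c1c(OCOC)cc(OCOC)c(C=O)c1O | intermediate
10 | 1-[2-hydroxy-4,6-bis(methoxymethoxy)-3-(2-methylbut-3-en-2-yl)phenyl]ethanol, racemic | C=CC(C)(C)c1c(OCOC)cc(OCOC)c(C(C)O)c1O | intermediate
11 | 1-[2-hydroxy-4,6-bis(methoxymethoxy)-3-(2-methylbut-3-en-2-yl)phenyl]ethanone | C=CC(C)(C)c1c(OCOC)cc(OCOC)c(C(C)=O)c1O | intermediate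
12 | 2-bromo-4,5-dihydroxybenzaldehyde | O=Cc1cc(O)c(O)cc1Br | starting material
13 | 3-chloro-3-methylbut-1-yne | C#CC(C)(C)Cl | starting material
14 | 2-bromo-5-hydroxy-4-[(2-methylbut-3-yn-2-yl)oxy]benzaldehyde | O=Cc1cc(O)c(OC(C)(C)C#C)cc1Br | intermediate
15 | 2-bromo-5-(methoxymethoxy)-4-[(2-methylbut-3-yn-2-yl)oxy]benzaldehyde | O=Cc1cc(OCOC)c(OC(C)(C)C#C)cc1Br | intermediate
16 | 5-bromo-8-(methoxymethoxy)-2,2-dimethyl-2H-chromene-6-carbaldehyde | O=Cc1cc(OCOC)c2OC(C)(C)C=Cc2c1Br | intermediate
17 | 1-bromo-3-methylbut-2-ene (prenyl bromide) | CC(C)=CCBr | starting material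
18 | lithium [5-bromo-8-(methoxymethoxy)-2,2-dimethyl-2H-chromen-6-yl](4-methylpiperazin-1-yl)methanolate, racemic | [Li+].[O-]C(N1CCN(C)CC1)c1cc(OCOC)c2OC(C)(C)C=Cc2c1Br | intermediate
19 | 5-lithio analogue of 18 | [Li+].[O-]C(N1CCN(C)CC1)c1cc(OCOC)c2OC(C)(C)C=Cc2c1[Li] | intermediate
20 | 5-(3-methylbut-2-en-1-yl) analogue of 18 | [Li+].[O-]C(N1CCN(C)CC1)c1cc(OCOC)c2OC(C)(C)C=Cc2c1CC=C(C)C | intermediate
21 | 8-(methoxymethoxy)-2,2-dimethyl-5-(3-methylbut-2-en-1-yl)-2H-chromene-6-carbaldehyde | O=Cc1cc(OCOC)c2OC(C)(C)C=Cc2c1CC=C(C)C | intermediate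
22 | (E)-1-[2-hydroxy-4,6-bis(methoxymethoxy)-3-(2-methylbut-3-en-2-yl)phenyl]-3-[8-(methoxymethoxy)-2,2-dimethyl-5-(3-methylbut-2-en-1-yl)-2H-chromen-6-yl]prop-2-en-1-one | C=CC(C)(C)c1c(OCOC)cc(OCOC)c(C(=O)/C=C/c2cc(OCOC)c3OC(C)(C)C=Cc3c2CC=C(C)C)c1O | intermediate
23 | trans-3-hydroxy-5,7-bis(methoxymethoxy)-2-[8-(methoxymethoxy)-2,2-dimethyl-5-(3-methylbut-2-en-1-yl)-2H-chromen-6-yl]-8-(2-methylbut-3-en-2-yl)chroman-4-one, racemic, (2R,3R) enantiomer drawn | CC(C)=CCc1c2C=CC(C)(C)Oc2c(OCOC)cc1[C@@H]3[C@H](C(=O)c4c(OCOC)cc(OCOC)c(C(C)(C)C=C)c4O3)O | intermediate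
24 | 3-hydroxy-5,7-bis(methoxymethoxy)-2-[8-(methoxymethoxy)-2,2-dimethyl-5-(3-methylbut-2-en-1-yl)-2H-chromen-6-yl]-8-(2-methylbut-3-en-2-yl)-4H-chromen-4-one | C=CC(C)(C)c1c(OCOC)cc(OCOC)c2c(=O)c(O)c(-c3cc(OCOC)c4c(c3CC=C(C)C)C=CC(C)(C)O4)oc12 | intermediate
25 | Broussoflavonol D | C=CC(C)(C)c1c(O)cc(O)c2c(=O)c(O)c(-c3cc(O)c4c(c3CC=C(C)C)C=CC(C)(C)O4)oc12 | target

Total step count: 13. Longest linear sequence: 9 steps (steps 1 to 6, then 11 to 13).

Steps most likely to fail

Step 2 (the labelled step). The crowded C6 carbanion may be too slow to attack an ester that is deactivated as its own enolate. The chain would then lactonise through O5 on quenching, or break by retro-Claisen cleavage on long heating. The fallback gives up the open-chain closure and places the 1,1-dimethylallyl group on a ready-made phloroglucinol ring by an aromatic Claisen rearrangement. It sets out from prenyl bromide 17 and comes back to the route at aldehyde 9. Commercial phloroglucinol is treated with two equivalents of MOMCl and i-Pr2NEt to give 3,5-bis(methoxymethoxy)phenol F1. F1 is O-alkylated with 17 (K2CO3, acetone) to 1,3-bis(methoxymethoxy)-5-[(3-methylbut-2-en-1-yl)oxy]benzene F2. Heating F2 in N,N-diethylaniline should carry the allyl unit with inversion to an ortho carbon and give 3,5-bis(methoxymethoxy)-2-(2-methylbut-3-en-2-yl)phenol F3. Casnati–Skattebøl ortho-formylation of F3 (MgCl2, Et3N, paraformaldehyde, MeCN, reflux) at its only free ortho position then delivers 9.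

Step 12. The phenoxide may close on Cα instead of Cβ of the oxidised enone (five-membered instead of six-membered closure). Both the 6'-alkoxy group and the ortho-substituted ring B favour this. The fallback separates ring closure from C3 oxygenation. It sets out from chalcone 22 and comes back at flavonol 24. NaOAc in refluxing EtOH should isomerise 22 by oxa-Michael addition to racemic 5,7-bis(methoxymethoxy)-2-[8-(methoxymethoxy)-2,2-dimethyl-5-(3-methylbut-2-en-1-yl)-2H-chromen-6-yl]-8-(2-methylbut-3-en-2-yl)chroman-4-one F4. Iodine in pyridine at 90 °C dehydrogenates F4 under buffered conditions to the corresponding 4H-chromen-4-one (flavone) F5. C3 lithiation of F5 with LiN(i-Pr)2 at −78 °C, trapping with B(OMe)3 and oxidation with H2O2 and AcOH install the 3-hydroxyl and give 24.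

Step 10. Alkylation of the doubly flanked aryllithium may be slow. Simple protonation (loss of bromine without C–C bond formation) or elimination of HBr from the allylic bromide would then take over. The fallback replaces the organolithium by a Stille cross-coupling. It sets out from 16 and comes back at 21. Compound 16, commercial tributyl(3-methylbut-2-en-1-yl)stannane and Pd(PPh3)4 are heated in DMF at 100 °C. The ortho formyl group should help oxidative addition to zerovalent palladium, and the crowded aryl group should couple at the CH2 terminus of the prenyl unit. The free aldehyde is tolerated, and no compound outside the list is made (F0).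

Further compounds
F1 | step 2 | 3,5-bis(methoxymethoxy)phenol | COCOc1cc(O)cc(OCOC)c1
F2 | step 2 | 1,3-bis(methoxymethoxy)-5-[(3-methylbut-2-en-1-yl)oxy]benzene | COCOc1cc(OCC=C(C)C)cc(OCOC)c1
F3 | step 2 | 3,5-bis(methoxymethoxy)-2-(2-methylbut-3-en-2-yl)phenol | C=CC(C)(C)c1c(O)cc(OCOC)cc1OCOC
F4 | step 12 | 5,7-bis(methoxymethoxy)-2-[8-(methoxymethoxy)-2,2-dimethyl-5-(3-methylbut-2-en-1-yl)-2H-chromen-6-yl]-8-(2-methylbut-3-en-2-yl)chroman-4-one, racemic | C=CC(C)(C)c1c(OCOC)cc(OCOC)c2C(=O)CC(c3cc(OCOC)c4c(c3CC=C(C)C)C=CC(C)(C)O4)Oc12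
F5 | step 12 | 5,7-bis(methoxymethoxy)-2-[8-(methoxymethoxy)-2,2-dimethyl-5-(3-methylbut-2-en-1-yl)-2H-chromen-6-yl]-8-(2-methylbut-3-en-2-yl)-4H-chromen-4-one | C=CC(C)(C)c1c(OCOC)cc(OCOC)c2c(=O)cc(-c3cc(OCOC)c4c(c3CC=C(C)C)C=CC(C)(C)O4)oc12
F0 | step 10 | none | none
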